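**Plan** (target numbering: C1 = ring carbon bearing CH2OBz (C7), C2 = vinylic CH, C3-OH, C4-OH, C5-OBz, C6-OH)
1. Retrosynthesis: the two benzoates (O-7, O-5) come off first; the ring C1=C2 double bond is then cut by re-inserting SO2 between C1 and C2, giving a thiepane 1,1-dioxide; its two C–S bonds are cut to an open chain C1–C6–C5–C4–C3–C2.
2. Enabling feature: C1 and C2 are the only sp2 ring atoms, and the four stereocentres between them (C6, C5, C4, C3) have the pattern of C-2 to C-5 of D-galactose. The carbocycle is therefore a galactose chain whose ends (sugar C-1 and C-6) need only be joined by a C=C bond, with C7 as one extra carbon on sugar C-1.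
3. Forward: a D-galactopyranoside is differentiated at O-3 (PMB, future benzoate) and C-6 (Cl), opened and extended by one carbon at C-1, then closed with sulfide to the seven-membered thiepane. Oxidation to the sulfone and Ramberg–Bäcklund ring contraction give the six-membered carbocycle with the double bond in place.
4. Stereochemistry: all four stereocentres are taken unchanged from D-galactose (sugar C-2, C-3, C-4, C-5 = target C6, C5, C4, C3). The sulfur-bearing carbon is carried as an epimer mixture and becomes sp2; the key step creates no stereocentre.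
5. Protecting groups: MOM on the three hydroxyls that stay free, PMB on the two that become benzoates.

Key step: step 11

Remark: phenyl 1-thio-β-D-galactopyranoside and (tributylstannyl)methanol are taken as the commercial starting materials. Acyclic C7 compounds are numbered as heptitols from the added carbon (C-1; C-3 to C-6 = C-2 to C-5 of D-galactose), and thiepanes as S-1, C-2 (bearing CH2OPMB) to C-7. The carbinol carbon made in step 6 (C-2) is carried as an epimer mixture because step 11 makes it sp2.

Step 1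
Reactants: 1 phenyl 1-thio-β-D-galactopyranoside
Product: 3 phenyl 3-O-(4-methoxybenzyl)-1-thio-β-D-galactopyranoside, via stannylene acetal 2 (not isolated)
Conditions: Bu2SnO, MeOH, reflux; evaporate; PMBCl, Bu4NI (cat.), toluene, 70 °C
Reagents that add atoms: 4-methoxybenzyl chloride, COc1ccc(CCl)cc1
Why: The dibutylstannylene acetal of the cis-3,4-diol activates the equatorial O-3, so alkylation gives the 3-O-PMB ether selectively (stannylene-mediated regioselective alkylation) and no stereocentre is touched.

Step 2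
Reactants: 3 phenyl 3-O-(4-methoxybenzyl)-1-thio-β-D-galactopyranoside
Product: 4 phenyl 6-chloro-6-deoxy-3-O-(4-methoxybenzyl)-1-thio-β-D-galactopyranoside
Conditions: PPh3, CCl4, pyridine, 0 → 50 °C
Reagents that add atoms: carbon tetrachloride, ClC(Cl)(Cl)Cl
Why: The Appel reaction converts only the primary 6-OH into the chloride (SN2 on the alkoxyphosphonium ion), O-3 being blocked so that no 3,6-anhydro ring can form; a chloride is chosen because it is too unreactive to close a 1,6-anhydro ring from the lactolate in step 6.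

Step 3
Reactants: 4 phenyl 6-chloro-6-deoxy-3-O-(4-methoxybenzyl)-1-thio-β-D-galactopyranoside
Product: 5 phenyl 6-chloro-6-deoxy-2,4-di-O-(methoxymethyl)-3-O-(4-methoxybenzyl)-1-thio-β-D-galactopyranoside
Conditions: MOMCl, i-Pr2NEt, CH2Cl2, 40 °C
Reagents that add atoms: chloromethyl methyl ether, COCCl
Why: Amine-mediated acetalisation caps both remaining secondary hydroxyls as MOM ethers without disturbing the primary chloride or the thioglycoside.

Step 4
Reactants: 5 phenyl 6-chloro-6-deoxy-2,4-di-O-(methoxymethyl)-3-O-(4-methoxybenzyl)-1-thio-β-D-galactopyranoside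
Product: 6 6-chloro-6-deoxy-2,4-di-O-(methoxymethyl)-3-O-(4-methoxybenzyl)-D-galactopyranose (anomer mixture)
Conditions: NBS, acetone/H2O (9:1), −15 °C
Reagents that add atoms: water, O
Why: NBS activates the anomeric sulfur as a bromosulfonium ion and water captures the oxocarbenium ion (thioglycoside hydrolysis), giving the lactol without touching C-2 to C-5.

Step 5
Reactants: 7 (tributylstannyl)methanol
Product: 8 tributyl{[(4-methoxybenzyl)oxy]methyl}stannane
Conditions: NaH, PMBCl, Bu4NI (cat.), THF/DMF, 0 °C → rt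
Reagents that add atoms: 4-methoxybenzyl chloride, COc1ccc(CCl)cc1
Why: Williamson etherification of the stannyl carbinol gives the stannane precursor of the PMB-protected hydroxymethyl anion.

Step 6
Reactants: 6 6-chloro-6-deoxy-2,4-di-O-(methoxymethyl)-3-O-(4-methoxybenzyl)-D-galactopyranose; 8 tributyl{[(4-methoxybenzyl)oxy]methyl}stannane
Product: 12 (2RS)-6,7-anhydro-3,5-di-O-(methoxymethyl)-1,4-di-O-(4-methoxybenzyl)heptitol, via alkoxymethyllithium 9 (not isolated), via open-chain aldehyde 10 (not isolated), via chlorohydrin diol 11 (not isolated)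
Conditions: 8 (3 equiv), n-BuLi, THF, −78 °C; then 6, −78 → −30 °C; H2O; crude 11, K2CO3, MeOH, rt
Reagents that add atoms: none
Why: Tin–lithium exchange gives the α-alkoxymethyllithium, which deprotonates the lactol and adds to its open-chain aldehyde (organolithium addition to a reducing sugar), and base then closes the liberated 5-alkoxide onto the primary chloride (3-exo-tet) to the terminal epoxide, which distinguishes O-5 from the new carbinol; the new centre forms unselectively, which does not matter because it becomes sp2 in step 11.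

Step 7
Reactants: 12 (2RS)-6,7-anhydro-3,5-di-O-(methoxymethyl)-1,4-di-O-(4-methoxybenzyl)heptitol
Product: 13 (2RS)-6,7-anhydro-3,5-di-O-(methoxymethyl)-1,4-di-O-(4-methoxybenzyl)heptitol 2-methanesulfonate
Conditions: MsCl, Et3N, CH2Cl2, 0 °C
Reagents that add atoms: methanesulfonyl chloride, CS(=O)(=O)Cl
Why: Sulfonylation of the only free hydroxyl gives the secondary mesylate, the epoxide being inert to MsCl/Et3N at 0 °C.

Step 8
Reactants: 13 (2RS)-6,7-anhydro-3,5-di-O-(methoxymethyl)-1,4-di-O-(4-methoxybenzyl)heptitol 2-methanesulfonate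
Product: 15 2-[(4-methoxybenzyloxy)methyl]-4-(4-methoxybenzyloxy)-3,5-bis(methoxymethoxy)thiepan-6-ol (C-2 epimers), via hydroxy thiolate 14 (not isolated)
Conditions: Na2S·9H2O, DMF/H2O, rt → 50 °C, 0.02 M
Reagents that add atoms: sodium sulfide (nonahydrate), [Na+].[Na+].[S-2]
Why: Sulfide opens the terminal epoxide at its CH2 carbon and the thiolate then displaces the secondary mesylate by 7-exo-tet SN2 (double alkylation of sulfide, as used for thiepanes from sugar bis-electrophiles); the four galactose-derived centres are untouched and the inverted sulfur-bearing carbon stays an epimer mixture.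

Step 9
Reactants: 15 2-[(4-methoxybenzyloxy)methyl]-4-(4-methoxybenzyloxy)-3,5-bis(methoxymethoxy)thiepan-6-ol
Product: 17 2-[(4-methoxybenzyloxy)methyl]-4-(4-methoxybenzyloxy)-3,5-bis(methoxymethoxy)thiepan-6-ol 1,1-dioxide, via sulfoxide 16 (not isolated)
Conditions: mCPBA (2.2 equiv), NaHCO3, CH2Cl2, 0 °C → rt
Reagents that add atoms: 3-chloroperbenzoic acid, OOC(=O)c1cccc(Cl)c1
Why: Two equivalents of peracid oxidise the sulfide through the sulfoxide to the sulfone chemoselectively, ethers and the free alcohol being inert under buffered conditions.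

Step 10
Reactants: 17 2-[(4-methoxybenzyloxy)methyl]-4-(4-methoxybenzyloxy)-3,5-bis(methoxymethoxy)thiepan-6-ol 1,1-dioxide
Product: 18 2-[(4-methoxybenzyloxy)methyl]-4-(4-methoxybenzyloxy)-3,5,6-tris(methoxymethoxy)thiepane 1,1-dioxide
Conditions: MOMCl, i-Pr2NEt, Bu4NI (cat.), CH2Cl2, 40 °C
Reagents that add atoms: chloromethyl methyl ether, COCCl
Why: The β-hydroxyl of the sulfone is capped before strong base is used, because a free β-hydroxy sulfone would fragment by retro-aldol cleavage, and MOMCl with an amine base does this without deprotonating the sulfone.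

Step 11
Reactants: 18 2-[(4-methoxybenzyloxy)methyl]-4-(4-methoxybenzyloxy)-3,5,6-tris(methoxymethoxy)thiepane 1,1-dioxide
Product: 21 1-[(4-methoxybenzyloxy)methyl]-5-(4-methoxybenzyloxy)-3,4,6-tris(methoxymethoxy)cyclohex-1-ene configured at C-3 to C-6 as the target, via α-bromo sulfone 19 (not isolated), via episulfone 20 (not isolated)
Conditions: KOH/Al2O3, BrCF2CF2Br, t-BuOH/CH2Cl2, 0 °C → rt
Reagents that add atoms: none
Why: Ramberg–Bäcklund ring contraction in its one-pot halogenative form: KOH on alumina deprotonates the sulfone at an α-carbon (kinetically the ring CH2), BrCF2CF2Br transfers Br+ to the carbanion and collapses to tetrafluoroethylene and bromide, the α'-carbanion displaces bromide in a 1,3-elimination to the thiirane 1,1-dioxide, and loss of SO2 forms the C=C bond, so the seven-membered sulfur ring contracts to the six-membered carbocycle. The closest known reaction type is the Ramberg–Bäcklund conversion of polyoxygenated thiepane 1,1-dioxides into cyclohexene polyols and of α-branched sulfones into trisubstituted alkenes. The only ring closure is the 3-exo-tet formation of the cis-fused episulfone, whose new C–C bond is the bond that completes the six-membered ring. No stereocentre is created: both C-2 epimers of 18 converge on one alkene, the ring enforces the Z geometry, and the four galactose-derived centres carry no acidic hydrogen and stay untouched. The selectivity needed is halogenation and 1,3-elimination in preference to β-elimination of alkoxide from the sulfonyl carbanions and to retro-aldol cleavage; it is secured by having every β-oxygen (ring O-3 and O-6 and the exocyclic CH2O) as an ether with no free β-OH, and by the halogen-transfer reagent, which brominates the carbanion as soon as it forms. Regiochemistry is not an issue, because bromination at either α-carbon leads to the same episulfone and the double bond can only lie between the two carbons that flanked sulfur, one of which carries the CH2OPMB group.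

Step 12
Reactants: 21 1-[(4-methoxybenzyloxy)methyl]-5-(4-methoxybenzyloxy)-3,4,6-tris(methoxymethoxy)cyclohex-1-ene
Product: 22 [5-hydroxy-3,4,6-tris(methoxymethoxy)cyclohex-1-en-1-yl]methanol configured as the target
Conditions: DDQ (3 equiv), CH2Cl2/pH 7 buffer (10:1), 0 °C → rt
Reagents that add atoms: none
Why: DDQ oxidises both electron-rich p-methoxybenzyl ethers by benzylic hydride abstraction and hydrolysis of the oxocarbenium ions (oxidative PMB cleavage), leaving MOM ethers and the alkene intact and unmasking exactly the two hydroxyls that carry benzoates in the target.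

Step 13
Reactants: 22 [5-hydroxy-3,4,6-tris(methoxymethoxy)cyclohex-1-en-1-yl]methanol
Product: 23 [5-(benzoyloxy)-3,4,6-tris(methoxymethoxy)cyclohex-1-en-1-yl]methyl benzoate configured as the target
Conditions: BzCl (2.5 equiv), pyridine, DMAP (cat.), CH2Cl2, 0 °C → rt
Reagents that add atoms: benzoyl chloride, O=C(Cl)c1ccccc1
Why: DMAP-catalysed acylation esterifies the primary allylic and the single free secondary hydroxyl, and since all other hydroxyls are blocked no regioselectivity is needed.

Step 14
Reactants: 23 [5-(benzoyloxy)-3,4,6-tris(methoxymethoxy)cyclohex-1-en-1-yl]methyl benzoate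
Product: 25 [(3R,4S,5R,6S)-5-(benzoyloxy)-3,4,6-trihydroxycyclohex-1-en-1-yl]methyl benzoate, via tris(bromomethyl) ether 24 (not isolated)
Conditions: Me2BBr, CH2Cl2, −78 °C; then THF/sat. aq. NaHCO3, −78 → 0 °C
Reagents that add atoms: none
Why: Bromodimethylborane cleaves the three MOM acetals at −78 °C to bromomethyl ethers that hydrolyse on bicarbonate quench (Lewis-acid acetal cleavage), conditions under which benzoates are not cleaved and the allylic C–O bonds are not ionised, while the low temperature and short buffered work-up suppress 1,2-benzoyl migration to the neighbouring hydroxyls.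

**Compound list**
1 | phenyl 1-thio-β-D-galactopyranoside | OC[C@H]1O[C@@H](Sc2ccccc2)[C@H](O)[C@@H](O)[C@H]1O | starting material
2 | phenyl 3,4-O-(dibutylstannylene)-1-thio-β-D-galactopyranoside | OC[C@H]1O[C@@H](Sc2ccccc2)[C@H](O)[C@H]2O[Sn](CCCC)(CCCC)O[C@@H]12 | intermediate
3 | phenyl 3-O-(4-methoxybenzyl)-1-thio-β-D-galactopyranoside | OC[C@H]1O[C@@H](Sc2ccccc2)[C@H](O)[C@@H](OCc2ccc(OC)cc2)[C@H]1O | intermediate
4 | phenyl 6-chloro-6-deoxy-3-O-(4-methoxybenzyl)-1-thio-β-D-galactopyranoside | ClC[C@H]1O[C@@H](Sc2ccccc2)[C@H](O)[C@@H](OCc2ccc(OC)cc2)[C@H]1O | intermediate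
5 | phenyl 6-chloro-6-deoxy-2,4-di-O-(methoxymethyl)-3-O-(4-methoxybenzyl)-1-thio-β-D-galactopyranoside | ClC[C@H]1O[C@@H](Sc2ccccc2)[C@H](OCOC)[C@@H](OCc2ccc(OC)cc2)[C@H]1OCOC | intermediate
6 | 6-chloro-6-deoxy-2,4-di-O-(methoxymethyl)-3-O-(4-methoxybenzyl)-D-galactopyranose (anomer mixture) | ClC[C@H]1OC(O)[C@H](OCOC)[C@@H](OCc2ccc(OC)cc2)[C@H]1OCOC | intermediate
7 | (tributylstannyl)methanol | CCCC[Sn](CCCC)(CCCC)CO | starting material
8 | tributyl{[(4-methoxybenzyl)oxy]methyl}stannane | CCCC[Sn](CCCC)(CCCC)COCc1ccc(OC)cc1 | intermediate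
9 | {[(4-methoxybenzyl)oxy]methyl}lithium | [Li]COCc1ccc(OC)cc1 | intermediate
10 | 6-chloro-6-deoxy-2,4-di-O-(methoxymethyl)-3-O-(4-methoxybenzyl)-aldehydo-D-galactose (open-chain form of 6, present as its lithium alkoxide) | O=C[C@H](OCOC)[C@@H](OCc1ccc(OC)cc1)[C@@H](OCOC)[C@H](O)CCl | intermediate
11 | (2RS)-7-chloro-7-deoxy-3,5-di-O-(methoxymethyl)-1,4-di-O-(4-methoxybenzyl)heptitol | COc1ccc(COCC(O)[C@H](OCOC)[C@@H](OCc2ccc(OC)cc2)[C@@H](OCOC)[C@H](O)CCl)cc1 | intermediate
12 | (2RS)-6,7-anhydro-3,5-di-O-(methoxymethyl)-1,4-di-O-(4-methoxybenzyl)heptitol | COc1ccc(COCC(O)[C@H](OCOC)[C@@H](OCc2ccc(OC)cc2)[C@@H](OCOC)[C@H]2CO2)cc1 | intermediate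
13 | 2-methanesulfonate of 12 | COc1ccc(COCC(OS(C)(=O)=O)[C@H](OCOC)[C@@H](OCc2ccc(OC)cc2)[C@@H](OCOC)[C@H]2CO2)cc1 | intermediate
14 | (2RS)-3,5-di-O-(methoxymethyl)-1,4-di-O-(4-methoxybenzyl)-7-thioheptitol 2-methanesulfonate (as thiolate) | COc1ccc(COCC(OS(C)(=O)=O)[C@H](OCOC)[C@@H](OCc2ccc(OC)cc2)[C@@H](OCOC)[C@H](O)CS)cc1 | intermediate
15 | 2-[(4-methoxybenzyloxy)methyl]-4-(4-methoxybenzyloxy)-3,5-bis(methoxymethoxy)thiepan-6-ol (C-2 epimers) | COc1ccc(COCC2[C@H](OCOC)[C@@H](OCc3ccc(OC)cc3)[C@@H](OCOC)[C@H](O)CS2)cc1 | intermediate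
16 | 1-oxide (sulfoxide) of 15 | COc1ccc(COCC2[C@H](OCOC)[C@@H](OCc3ccc(OC)cc3)[C@@H](OCOC)[C@H](O)CS2=O)cc1 | intermediate
17 | 1,1-dioxide (sulfone) of 15 | COc1ccc(COCC2[C@H](OCOC)[C@@H](OCc3ccc(OC)cc3)[C@@H](OCOC)[C@H](O)CS2(=O)=O)cc1 | intermediate
18 | 2-[(4-methoxybenzyloxy)methyl]-4-(4-methoxybenzyloxy)-3,5,6-tris(methoxymethoxy)thiepane 1,1-dioxide | COc1ccc(COCC2[C@H](OCOC)[C@@H](OCc3ccc(OC)cc3)[C@@H](OCOC)[C@H](OCOC)CS2(=O)=O)cc1 | intermediate
19 | 7-bromo derivative of 18 | COc1ccc(COCC2[C@H](OCOC)[C@@H](OCc3ccc(OC)cc3)[C@@H](OCOC)[C@H](OCOC)C(Br)S2(=O)=O)cc1 | intermediate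
20 | 1-[(4-methoxybenzyloxy)methyl]-3-(4-methoxybenzyloxy)-2,4,5-tris(methoxymethoxy)-7-thiabicyclo[4.1.0]heptane 7,7-dioxide | COc1ccc(COCC23[C@H](OCOC)[C@@H](OCc4ccc(OC)cc4)[C@@H](OCOC)[C@H](OCOC)C2S3(=O)=O)cc1 | intermediate
21 | 1-[(4-methoxybenzyloxy)methyl]-5-(4-methoxybenzyloxy)-3,4,6-tris(methoxymethoxy)cyclohex-1-ene (C-3 to C-6 as in the target) | COc1ccc(COCC2=C[C@@H](OCOC)[C@H](OCOC)[C@H](OCc3ccc(OC)cc3)[C@H]2OCOC)cc1 | intermediate
22 | [5-hydroxy-3,4,6-tris(methoxymethoxy)cyclohex-1-en-1-yl]methanol (configured as the target) | OCC1=C[C@@H](OCOC)[C@H](OCOC)[C@H](O)[C@H]1OCOC | intermediate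
23 | [5-(benzoyloxy)-3,4,6-tris(methoxymethoxy)cyclohex-1-en-1-yl]methyl benzoate (configured as the target) | O=C(OCC1=C[C@@H](OCOC)[C@H](OCOC)[C@H](OC(=O)c2ccccc2)[C@H]1OCOC)c1ccccc1 | intermediate
24 | [5-(benzoyloxy)-3,4,6-tris(bromomethoxy)cyclohex-1-en-1-yl]methyl benzoate | O=C(OCC1=C[C@@H](OCBr)[C@H](OCBr)[C@H](OC(=O)c2ccccc2)[C@H]1OCBr)c1ccccc1 | intermediate
25 | [(3R,4S,5R,6S)-5-(benzoyloxy)-3,4,6-trihydroxycyclohex-1-en-1-yl]methyl benzoate | O=C(OCC1=C[C@@H](O)[C@H](O)[C@H](OC(=O)c2ccccc2)[C@H]1O)c1ccccc1 | target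

**Step count and risks**
Total step count: 14. Longest linear sequence: 13 (steps 1–4 and 6–14, from compound 1).

The three steps most likely to fail are steps 6, 8 and 11.

Step 6: the lithium lactolate may open to the aldehyde too slowly at the temperatures at which the alkoxymethyllithium survives, so that the reagent is lost by protonation or 1,2-shift before it adds. The fallback sets out from lactol 6 and performs the addition on a true aldehyde after the epoxide is already in place. NaBH4 in EtOH should reduce 6 to 6-chloro-6-deoxy-2,4-di-O-(methoxymethyl)-3-O-(4-methoxybenzyl)-D-galactitol F1. K2CO3 in MeOH should close the chlorohydrin to 5,6-anhydro-2,4-di-O-(methoxymethyl)-3-O-(4-methoxybenzyl)-D-galactitol F2. Dess–Martin periodinane should oxidise the primary alcohol to 5,6-anhydro-2,4-di-O-(methoxymethyl)-3-O-(4-methoxybenzyl)-aldehydo-D-galactose F3. Addition of organolithium 9 at −78 °C with a cold quench should then return to the route at epoxy alcohol 12.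

Step 8: ring closure at the hindered secondary mesylate may be slow, so that intermolecular S-alkylation to oligomers or elimination of the mesylate takes over. The fallback sets out from epoxy alcohol 12 and makes the C–S bond at the secondary carbon intermolecularly, closing the ring at the primary carbon instead. A Mitsunobu reaction (PPh3, DIAD, AcSH, THF, 0 °C) should give the inverted (2RS)-2-S-acetyl-6,7-anhydro-3,5-di-O-(methoxymethyl)-1,4-di-O-(4-methoxybenzyl)-2-thioheptitol F4. NaOMe in degassed MeOH at high dilution should free the thiolate, which opens the terminal epoxide at its CH2 carbon (7-endo, as in thiepane formation from dianhydrohexitols), returning to the route at thiepane 15.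

Step 11: β-elimination of alkoxide from the sulfonyl carbanions, or a second bromination, may compete with the 1,3-elimination while excess base and halogen donor are present together. The fallback sets out from thiepane 15 and uses the classical two-stage sequence, in which the halogen is introduced at the sulfide oxidation level. MOMCl and i-Pr2NEt should give 2-[(4-methoxybenzyloxy)methyl]-4-(4-methoxybenzyloxy)-3,5,6-tris(methoxymethoxy)thiepane F5. NCS in CCl4 at 0 °C should chlorinate α to sulfur, giving 7-chloro-2-[(4-methoxybenzyloxy)methyl]-4-(4-methoxybenzyloxy)-3,5,6-tris(methoxymethoxy)thiepane F6 (either α-regioisomer leads to the same alkene). Immediate oxidation with mCPBA at −20 °C should give the 7-chloro-thiepane 1,1-dioxide F7. One equivalent of t-BuOK in THF at −78 °C should then effect the 1,3-elimination and SO2 loss, returning to the route at cyclohexene 21.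

**Further compounds**
F1 | step 6 | 6-chloro-6-deoxy-2,4-di-O-(methoxymethyl)-3-O-(4-methoxybenzyl)-D-galactitol | OC[C@H](OCOC)[C@@H](OCc1ccc(OC)cc1)[C@@H](OCOC)[C@H](O)CCl
F2 | step 6 | 5,6-anhydro-2,4-di-O-(methoxymethyl)-3-O-(4-methoxybenzyl)-D-galactitol | OC[C@H](OCOC)[C@@H](OCc1ccc(OC)cc1)[C@@H](OCOC)[C@H]1CO1
F3 | step 6 | 5,6-anhydro-2,4-di-O-(methoxymethyl)-3-O-(4-methoxybenzyl)-aldehydo-D-galactose | O=C[C@H](OCOC)[C@@H](OCc1ccc(OC)cc1)[C@@H](OCOC)[C@H]1CO1
F4 | step 8 | (2RS)-2-S-acetyl-6,7-anhydro-3,5-di-O-(methoxymethyl)-1,4-di-O-(4-methoxybenzyl)-2-thioheptitol | COc1ccc(COCC(SC(C)=O)[C@H](OCOC)[C@@H](OCc2ccc(OC)cc2)[C@@H](OCOC)[C@H]2CO2)cc1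
F5 | step 11 | 2-[(4-methoxybenzyloxy)methyl]-4-(4-methoxybenzyloxy)-3,5,6-tris(methoxymethoxy)thiepane | COc1ccc(COCC2[C@H](OCOC)[C@@H](OCc3ccc(OC)cc3)[C@@H](OCOC)[C@H](OCOC)CS2)cc1
F6 | step 11 | 7-chloro-2-[(4-methoxybenzyloxy)methyl]-4-(4-methoxybenzyloxy)-3,5,6-tris(methoxymethoxy)thiepane | COc1ccc(COCC2[C@H](OCOC)[C@@H](OCc3ccc(OC)cc3)[C@@H](OCOC)[C@H](OCOC)C(Cl)S2)cc1
F7 | step 11 | 7-chloro-2-[(4-methoxybenzyloxy)methyl]-4-(4-methoxybenzyloxy)-3,5,6-tris(methoxymethoxy)thiepane 1,1-dioxide | COc1ccc(COCC2[C@H](OCOC)[C@@H](OCc3ccc(OC)cc3)[C@@H](OCOC)[C@H](OCOC)C(Cl)S2(=O)=O)cc1
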